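The atoms of the carbocycle (ring A) are numbered as follows. C1 bears the CH2OAr arm (C8), C2 bears the exocyclic methylene (C7), C3 and C4 are CH2, C5 bears OAc, and C6 bears the two methyls. The plan opens ring A at C2–C3. C3 is a plain, non-stereogenic CH2 next to the methylidene carbon, so this bond can be made as a C2=C3 ring alkene and the unsaturation shifted to C2=C7 afterwards. One ring-closing metathesis between an alpha-substituted acrylate (C2, ester carbon C7) and an allyl terminus (C3) builds ring A in a single operation. The precursor is an acyclic diene that already holds C1 (auxiliary-controlled alkylation) and C5 (allylboration) on either side of C6.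

Key step: step 9

Remarks on the design
- **Ester choice.** In the open-chain diene the C5 hydroxyl is delta to the ester carbonyl C7, with the C6 gem-dimethyl group in between. This arrangement favours closure to an alpha-methylene-delta-lactone. Such a lactone could not undergo the metathesis, because the product would be a 2-oxabicyclo[2.2.2]octene with a bridgehead alkene. The acrylate is therefore carried as its tert-butyl ester. The bulky ester blocks this lactonisation and also the earlier gamma-lactonisation of the C8 alcohol, without an extra protecting-group step.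
- **Origin of C1.** C1 is set by enolate alkylation of a purchased acid that already contains the crowded C1–C6 bond. No tetrasubstituted nucleophile has to be joined to a secondary allylic carbon.
- **CIP labels.** The label at C1 switches between S and R along the route only because the ranking of C2 against C6 changes. The spatial arrangement is the same throughout.
- **Assumption.** 3,3-Dimethylpent-4-enoic acid and the pentane solution of (+)-B-allyldiisopinocampheylborane are taken as purchasable.

Step 1
Reactants: 1 3,3-dimethylpent-4-enoic acid; 2 (4S)-4-benzyl-1,3-oxazolidin-2-one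
Product: 4 (4S)-4-benzyl-3-(3,3-dimethylpent-4-enoyl)-1,3-oxazolidin-2-one, via mixed pivalic anhydride 3 (not isolated)
Conditions: t-BuCOCl, Et3N, THF, −20 °C; then LiCl, 2, −20 °C to rt
Reagents that add atoms: none
Why: N-Acylation of an oxazolidinone through a mixed anhydride: the pivaloyl carbonyl is shielded by its tert-butyl group, so the LiCl-activated carbamate nitrogen should take up the 3,3-dimethylpent-4-enoyl residue, and no stereocentre is involved.

Step 2
Reactants: 4 (4S)-4-benzyl-3-(3,3-dimethylpent-4-enoyl)-1,3-oxazolidin-2-one; 5 tert-butyl bromoacetate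
Product: 7 tert-butyl (3S)-3-{[(4S)-4-benzyl-2-oxo-1,3-oxazolidin-3-yl]carbonyl}-4,4-dimethylhex-5-enoate, via sodium Z-enolate 6 (not isolated)
Conditions: NaN(SiMe3)2, THF, −78 °C; then 5, −78 to −30 °C
Reagents that add atoms: none
Why: Evans asymmetric alkylation: the chelated sodium Z-enolate exposes only the face opposite the benzyl group to the reactive alpha-bromo ester, which forms C1–C2 and sets C1 in the sense required by the target (3S in 7), the diastereomeric imide being removable by chromatography.

Step 3
Reactants: 7 tert-butyl (3S)-3-{[(4S)-4-benzyl-2-oxo-1,3-oxazolidin-3-yl]carbonyl}-4,4-dimethylhex-5-enoate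
Product: 8 tert-butyl (3S)-3-(hydroxymethyl)-4,4-dimethylhex-5-enoate
Conditions: LiBH4, MeOH (1 equiv), Et2O, 0 °C
Reagents that add atoms: none
Why: Reductive removal of the auxiliary: LiBH4 should reduce the activated exocyclic imide carbonyl (C8) to the primary alcohol without touching the tert-butyl ester, the vinyl group or C1, and the bulky ester holds back gamma-lactonisation.

Step 4
Reactants: 8 tert-butyl (3S)-3-(hydroxymethyl)-4,4-dimethylhex-5-enoate
Product: 9 tert-butyl (3S)-3-{[(tert-butyldimethylsilyl)oxy]methyl}-4,4-dimethylhex-5-enoate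
Conditions: TBSCl, imidazole, CH2Cl2, rt
Reagents that add atoms: tert-butyldimethylsilyl chloride CC(C)(C)[Si](C)(C)Cl
Why: Standard silylation of a primary alcohol, which masks C8–OH against the strong base, the ozone, the borane and the hydride used later.

Step 5
Reactants: 9 tert-butyl (3S)-3-{[(tert-butyldimethylsilyl)oxy]methyl}-4,4-dimethylhex-5-enoate
Product: 11 tert-butyl (3S)-3-{[(tert-butyldimethylsilyl)oxy]methyl}-2-[(dimethylamino)methyl]-4,4-dimethylhex-5-enoate (both C2 epimers), via lithium enolate 10 (not isolated)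
Conditions: LiN(i-Pr)2, THF, −78 °C; then Eschenmoser's salt, −78 °C to rt
Reagents that add atoms: N,N-dimethylmethyleneiminium iodide (Eschenmoser's salt) C=[N+](C)C.[I-]
Why: Mannich-type aminomethylation of an ester enolate with Eschenmoser's salt: only the C2 methylene next to the ester is acidic, and the new centre at C2 need not be controlled because it becomes sp2 in the next step.

Step 6
Reactants: 11 tert-butyl (3S)-3-{[(tert-butyldimethylsilyl)oxy]methyl}-2-[(dimethylamino)methyl]-4,4-dimethylhex-5-enoate
Product: 13 tert-butyl (3R)-3-{[(tert-butyldimethylsilyl)oxy]methyl}-4,4-dimethyl-2-methylidenehex-5-enoate, via trimethylammonium iodide 12 (not isolated)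
Conditions: MeI, MeOH, rt; evaporate; then DBU, CH2Cl2, rt
Reagents that add atoms: none
Why: Quaternisation followed by E1cB (Hofmann-type) elimination of trimethylamine is the classical alpha-methylenation of esters and should give the 1,1-disubstituted acrylate without touching C1, whose hydrogen is not activated by the ester.

Step 7
Reactants: 13 tert-butyl (3R)-3-{[(tert-butyldimethylsilyl)oxy]methyl}-4,4-dimethyl-2-methylidenehex-5-enoate
Product: 15 tert-butyl (3R)-3-{[(tert-butyldimethylsilyl)oxy]methyl}-4,4-dimethyl-2-methylidene-5-oxopentanoate, via secondary ozonide 14 (not isolated)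
Conditions: O3, CH2Cl2, −78 °C (Sudan Red 7B end point); then PPh3, −78 °C to rt
Reagents that add atoms: ozone [O-][O+]=O
Why: Chemoselective ozonolysis: electrophilic ozone should consume the electron-rich monosubstituted vinyl group well before the electron-poor acrylate alkene, the dye marks the end point, and PPh3 reduces the ozonide to the non-enolisable C5 aldehyde.

Step 8
Reactants: 15 tert-butyl (3R)-3-{[(tert-butyldimethylsilyl)oxy]methyl}-4,4-dimethyl-2-methylidene-5-oxopentanoate; 16 (+)-B-allyldiisopinocampheylborane (from (−)-alpha-pinene)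
Product: 18 tert-butyl (3R,5R)-3-{[(tert-butyldimethylsilyl)oxy]methyl}-5-hydroxy-4,4-dimethyl-2-methylideneoct-7-enoate, via diisopinocampheylborinate 17 (not isolated)
Conditions: 16 (salt-free), Et2O, −78 °C; then NaBO3·4H2O, THF/H2O, rt
Reagents that add atoms: none
Why: Brown asymmetric allylboration through a closed chair transition state: the reagent derived from (−)-alpha-pinene delivers allyl to the Re face of the alpha-quaternary aldehyde and thereby sets C5 as R under reagent control, while the mild perborate work-up spares the acrylate and the tert-butyl ester cannot lactonise.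

Step 9
Reactants: 18 tert-butyl (3R,5R)-3-{[(tert-butyldimethylsilyl)oxy]methyl}-5-hydroxy-4,4-dimethyl-2-methylideneoct-7-enoate
Product: 19 tert-butyl (4R,6R)-6-{[(tert-butyldimethylsilyl)oxy]methyl}-4-hydroxy-5,5-dimethylcyclohex-1-ene-1-carboxylate (cis)
Conditions: second-generation Grubbs catalyst RuCl2(=CHPh)(H2IMes)(PCy3) (5–10 mol %), 1,4-benzoquinone (10 mol %), toluene (0.005 M), 80 °C, argon sparge
Reagents that add atoms: none
Why: Olefin metathesis by the Chauvin mechanism: the ruthenium benzylidene should first exchange with the unhindered monosubstituted alkene of the allyl group (C3), the new alkylidene then adds across the C2=CH2 bond of the acrylate to give a ruthenacyclobutane, and cycloreversion releases 19 together with a ruthenium methylidene that carries the chain with loss of ethylene. The closest known reaction type is ring-closing metathesis of alpha-substituted acrylates with terminal alkenes to cyclohex-1-enecarboxylates on N-heterocyclic-carbene ruthenium catalysts. Ring A is closed as a six-membered ring by intramolecular alkylidene transfer that forms the endocyclic C2=C3 bond, and the C6 gem-dimethyl group favours the folded conformer that brings C2 and C3 together. No stereocentre is created, and C1 and C5 are carried through unchanged under these neutral conditions to give the cis product. The selectivity needed is ring closure over intermolecular coupling of the allyl terminus, which high dilution, removal of ethylene and the reluctance of the electron-poor 1,1-disubstituted alkene to homodimerise should secure, while 1,4-benzoquinone suppresses hydride-induced alkene migration. The free C5 hydroxyl is tolerated by the catalyst, and the tert-butyl ester keeps it from lactonising before the ring is closed.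

Step 10
Reactants: 19 tert-butyl (4R,6R)-6-{[(tert-butyldimethylsilyl)oxy]methyl}-4-hydroxy-5,5-dimethylcyclohex-1-ene-1-carboxylate
Product: 20 (1R,5S)-5-{[(tert-butyldimethylsilyl)oxy]methyl}-4-(hydroxymethyl)-6,6-dimethylcyclohex-3-en-1-ol
Conditions: i-Bu2AlH (4 equiv), CH2Cl2, −78 to 0 °C; aq. KNaC4H4O6 (potassium sodium tartrate)
Reagents that add atoms: none
Why: 1,2-Reduction of an alpha,beta-unsaturated ester with i-Bu2AlH gives the primary allylic alcohol at C7, the free C5 hydroxyl merely consuming one equivalent of hydride and the silyl ether being inert.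

Step 11
Reactants: 20 (1R,5S)-5-{[(tert-butyldimethylsilyl)oxy]methyl}-4-(hydroxymethyl)-6,6-dimethylcyclohex-3-en-1-ol
Product: 23 (1R,3S)-3-{[(tert-butyldimethylsilyl)oxy]methyl}-2,2-dimethyl-4-methylidenecyclohexan-1-ol, via N-allyl sulfonylhydrazine 21 (not isolated), via allylic diazene 22 (not isolated)
Conditions: PPh3, DEAD, 2-nitrobenzenesulfonylhydrazide, N-methylmorpholine, −30 °C; then rt
Reagents that add atoms: none
Why: Myers reductive allylic transposition: Mitsunobu displacement takes place only at the primary allylic C7–OH (the neopentyl-type secondary C5–OH is inert), loss of the sulfinic acid on warming gives the monoalkyl diazene, and its retro-ene loss of N2 places hydrogen on the non-stereogenic C3 while the alkene moves to C2=C7.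

Step 12
Reactants: 23 (1R,3S)-3-{[(tert-butyldimethylsilyl)oxy]methyl}-2,2-dimethyl-4-methylidenecyclohexan-1-ol
Product: 24 (1R,3S)-3-{[(tert-butyldimethylsilyl)oxy]methyl}-2,2-dimethyl-4-methylidenecyclohexyl acetate
Conditions: Ac2O, pyridine, DMAP (cat.), CH2Cl2, rt
Reagents that add atoms: acetic anhydride CC(=O)OC(C)=O
Why: DMAP-catalysed acetylation of the only free hydroxyl installs the C5 acetate with retention, and it is done before C8–OH is released because a free cis C5–OH would trap an activated C8 as a bridged 6-oxabicyclo[3.2.1]octane ether.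

Step 13
Reactants: 24 (1R,3S)-3-{[(tert-butyldimethylsilyl)oxy]methyl}-2,2-dimethyl-4-methylidenecyclohexyl acetate
Product: 25 (1R,3S)-3-(hydroxymethyl)-2,2-dimethyl-4-methylidenecyclohexyl acetate
Conditions: HF·pyridine, pyridine, THF, 0 °C to rt
Reagents that add atoms: none
Why: Fluoride-induced cleavage of the primary silyl ether under buffered, weakly acidic conditions should leave the acetate in place (no base to trigger acyl migration) and should not isomerise the exocyclic alkene.

Step 14
Reactants: 25 (1R,3S)-3-(hydroxymethyl)-2,2-dimethyl-4-methylidenecyclohexyl acetate; 26 umbelliferone (7-hydroxy-2H-chromen-2-one)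
Product: 27 (1R,3S)-2,2-dimethyl-4-methylidene-3-{[(2-oxo-2H-chromen-7-yl)oxy]methyl}cyclohexyl acetate (target)
Conditions: PPh3, DIAD, THF, 0 °C to rt
Reagents that add atoms: none
Why: Mitsunobu etherification: the acidic 7-hydroxyl of umbelliferone displaces the oxyphosphonium ion at the primary, non-stereogenic C8, so C1 and C5 are untouched and the last product is the target.

Compound list
1 | 3,3-dimethylpent-4-enoic acid | C=CC(C)(C)CC(=O)O | starting material
2 | (4S)-4-benzyl-1,3-oxazolidin-2-one | O=C1N[C@@H](Cc2ccccc2)CO1 | starting material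
3 | 3,3-dimethylpent-4-enoic pivalic anhydride | C=CC(C)(C)CC(=O)OC(=O)C(C)(C)C | intermediate
4 | (4S)-4-benzyl-3-(3,3-dimethylpent-4-enoyl)-1,3-oxazolidin-2-one | C=CC(C)(C)CC(=O)N1C(=O)OC[C@@H]1Cc1ccccc1 | intermediate
5 | tert-butyl bromoacetate | CC(C)(C)OC(=O)CBr | starting material
6 | sodium (Z)-enolate of 4 | [Na+].[O-]/C(=C\C(C)(C)C=C)N1C(=O)OC[C@@H]1Cc1ccccc1 | intermediate
7 | tert-butyl (3S)-3-{[(4S)-4-benzyl-2-oxo-1,3-oxazolidin-3-yl]carbonyl}-4,4-dimethylhex-5-enoate | C=CC(C)(C)[C@H](CC(=O)OC(C)(C)C)C(=O)N1C(=O)OC[C@@H]1Cc1ccccc1 | intermediate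
8 | tert-butyl (3S)-3-(hydroxymethyl)-4,4-dimethylhex-5-enoate | C=CC(C)(C)[C@H](CC(=O)OC(C)(C)C)CO | intermediate
9 | tert-butyl (3S)-3-{[(tert-butyldimethylsilyl)oxy]methyl}-4,4-dimethylhex-5-enoate | C=CC(C)(C)[C@H](CC(=O)OC(C)(C)C)CO[Si](C)(C)C(C)(C)C | intermediate
10 | lithium enolate of 9 | [Li+].[O-]C(OC(C)(C)C)=C[C@H](CO[Si](C)(C)C(C)(C)C)C(C)(C)C=C | intermediate
11 | tert-butyl (3S)-3-{[(tert-butyldimethylsilyl)oxy]methyl}-2-[(dimethylamino)methyl]-4,4-dimethylhex-5-enoate (both C2 epimers) | CN(C)CC(C(=O)OC(C)(C)C)[C@H](CO[Si](C)(C)C(C)(C)C)C(C)(C)C=C | intermediate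
12 | N,N,N-trimethylammonium iodide derived from 11 | C[N+](C)(C)CC(C(=O)OC(C)(C)C)[C@H](CO[Si](C)(C)C(C)(C)C)C(C)(C)C=C.[I-] | intermediate
13 | tert-butyl (3R)-3-{[(tert-butyldimethylsilyl)oxy]methyl}-4,4-dimethyl-2-methylidenehex-5-enoate | C=C(C(=O)OC(C)(C)C)[C@H](CO[Si](C)(C)C(C)(C)C)C(C)(C)C=C | intermediate
14 | 1,2,4-trioxolane (secondary ozonide) of the vinyl group of 13 | C=C(C(=O)OC(C)(C)C)[C@H](CO[Si](C)(C)C(C)(C)C)C(C)(C)C1OCOO1 | intermediate
15 | tert-butyl (3R)-3-{[(tert-butyldimethylsilyl)oxy]methyl}-4,4-dimethyl-2-methylidene-5-oxopentanoate | C=C(C(=O)OC(C)(C)C)[C@H](CO[Si](C)(C)C(C)(C)C)C(C)(C)C=O | intermediate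
16 | (+)-B-allyldiisopinocampheylborane (from (−)-alpha-pinene) | C=CCB([C@H]1C[C@H]2C[C@@H]([C@@H]1C)C2(C)C)[C@H]1C[C@H]2C[C@@H]([C@@H]1C)C2(C)C | starting material
17 | O-(diisopinocampheylboryl) derivative of 18 (borinate ester) | C=C(C(=O)OC(C)(C)C)[C@H](CO[Si](C)(C)C(C)(C)C)C(C)(C)[C@H](OB([C@H]1C[C@H]2C[C@@H]([C@@H]1C)C2(C)C)[C@H]1C[C@H]2C[C@@H]([C@@H]1C)C2(C)C)CC=C | intermediate
18 | tert-butyl (3R,5R)-3-{[(tert-butyldimethylsilyl)oxy]methyl}-5-hydroxy-4,4-dimethyl-2-methylideneoct-7-enoate | C=C(C(=O)OC(C)(C)C)[C@H](CO[Si](C)(C)C(C)(C)C)C(C)(C)[C@H](O)CC=C | intermediate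
19 | tert-butyl (4R,6R)-6-{[(tert-butyldimethylsilyl)oxy]methyl}-4-hydroxy-5,5-dimethylcyclohex-1-ene-1-carboxylate (cis) | CC(C)(C)OC(=O)C1=CC[C@@H](O)C(C)(C)[C@H]1CO[Si](C)(C)C(C)(C)C | intermediate
20 | (1R,5S)-5-{[(tert-butyldimethylsilyl)oxy]methyl}-4-(hydroxymethyl)-6,6-dimethylcyclohex-3-en-1-ol | OCC1=CC[C@@H](O)C(C)(C)[C@H]1CO[Si](C)(C)C(C)(C)C | intermediate
21 | N-alkyl-N-(2-nitrobenzenesulfonyl)hydrazine formed at C7 of 20 | NN(CC1=CC[C@@H](O)C(C)(C)[C@H]1CO[Si](C)(C)C(C)(C)C)S(=O)(=O)c1ccccc1[N+](=O)[O-] | intermediate
22 | allylic monoalkyl diazene at C7 | N=NCC1=CC[C@@H](O)C(C)(C)[C@H]1CO[Si](C)(C)C(C)(C)C | intermediate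
23 | (1R,3S)-3-{[(tert-butyldimethylsilyl)oxy]methyl}-2,2-dimethyl-4-methylidenecyclohexan-1-ol | C=C1CC[C@@H](O)C(C)(C)[C@H]1CO[Si](C)(C)C(C)(C)C | intermediate
24 | (1R,3S)-3-{[(tert-butyldimethylsilyl)oxy]methyl}-2,2-dimethyl-4-methylidenecyclohexyl acetate | C=C1CC[C@@H](OC(C)=O)C(C)(C)[C@H]1CO[Si](C)(C)C(C)(C)C | intermediate
25 | (1R,3S)-3-(hydroxymethyl)-2,2-dimethyl-4-methylidenecyclohexyl acetate | C=C1CC[C@@H](OC(C)=O)C(C)(C)[C@H]1CO | intermediate
26 | umbelliferone (7-hydroxy-2H-chromen-2-one) | O=c1ccc2ccc(O)cc2o1 | starting material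
27 | (1R,3S)-2,2-dimethyl-4-methylidene-3-{[(2-oxo-2H-chromen-7-yl)oxy]methyl}cyclohexyl acetate | C=C1CC[C@@H](OC(C)=O)C(C)(C)[C@H]1COc1ccc2ccc(=O)oc2c1 | target

Total step count: 14. Longest linear sequence: 14 steps (1 to 27). Compounds 2, 5, 16 and 26 are purchased.

Steps most likely to fail

**Step 9.** The catalyst may load on the allyl end but fail to engage the crowded, electron-poor 1,1-disubstituted alkene. Intermolecular coupling of the allyl termini or hydride-induced alkene migration would then overtake cyclisation. The fallback sets out from 18 and returns at 20. The ester is reduced first (i-Bu2AlH, CH2Cl2, −78 to 0 °C) to (3S,5R)-3-{[(tert-butyldimethylsilyl)oxy]methyl}-4,4-dimethyl-2-methylideneoct-7-ene-1,5-diol F1. Its electron-neutral 2-substituted allylic alcohol alkene is a more willing metathesis partner. Ring closure of F1 with RuCl2(=CHPh)(H2IMes)(PCy3) in dilute toluene forms the same C2=C3 bond and gives 20 directly, with no change in step count.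

**Step 3.** Hydride may attack the ring carbonyl of the auxiliary instead of the very crowded exocyclic acyl carbon (endocyclic cleavage). Alternatively the reduction may be slow enough for lactonisation to set in. The fallback sets out from 7 and returns at 8. Hydroperoxide-mediated hydrolysis (LiOH, H2O2, THF/H2O, 0 °C) is selective for the exocyclic carbonyl and gives (2S)-2-[2-(tert-butoxy)-2-oxoethyl]-3,3-dimethylpent-4-enoic acid F2. Isobutyl chloroformate and N-methylmorpholine (THF, −15 °C) convert F2 into the isobutyl carbonic mixed anhydride F3. NaBH4 (THF/H2O, 0 °C) reduces F3 to 8 without touching the tert-butyl ester or the vinyl group.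

**Step 14.** Substitution at the beta-branched C8 oxyphosphonium ion may be so slow that the azodicarboxylate–phosphine adduct is consumed unproductively. The fallback sets out from 25 and returns at 27. Mesylation (MsCl, Et3N, CH2Cl2, 0 °C) gives (1R,3S)-3-{[(methanesulfonyl)oxy]methyl}-2,2-dimethyl-4-methylidenecyclohexyl acetate F4. This is displaced by the phenoxide of 26 (Cs2CO3, DMF, 60 °C) in a Williamson-type SN2 reaction that can be heated and driven with excess nucleophile.

Further compounds
F1 | step 9 | (3S,5R)-3-{[(tert-butyldimethylsilyl)oxy]methyl}-4,4-dimethyl-2-methylideneoct-7-ene-1,5-diol | C=C(CO)[C@H](CO[Si](C)(C)C(C)(C)C)C(C)(C)[C@H](O)CC=C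
F2 | step 3 | (2S)-2-[2-(tert-butoxy)-2-oxoethyl]-3,3-dimethylpent-4-enoic acid | C=CC(C)(C)[C@H](CC(=O)OC(C)(C)C)C(=O)O
F3 | step 3 | (2S)-2-[2-(tert-butoxy)-2-oxoethyl]-3,3-dimethylpent-4-enoic isobutyl carbonic anhydride | C=CC(C)(C)[C@H](CC(=O)OC(C)(C)C)C(=O)OC(=O)OCC(C)C
F4 | step 14 | (1R,3S)-3-{[(methanesulfonyl)oxy]methyl}-2,2-dimethyl-4-methylidenecyclohexyl acetate | C=C1CC[C@@H](OC(C)=O)C(C)(C)[C@H]1COS(C)(=O)=O
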